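Start from the small charge of second nucleophile, 0.500 equiv on the starting material, and follow where it goes: the intermediate can capture it early, and target can consume it later.

common to all: starting material 0.10 M; protic impurity 0.0500 M; time 12 h

| charge | first nucleophile | second nucleophile | temperature | remark |
|---|---|---|---|---|
| zeta | 1.20 equiv (in portions, 3, over 2.5 h) | 0.500 equiv | 110 °C | first portion at the start, last at 2.5 h |
| epsilon | 1.20 equiv (fed, over 2.5 h) | 0.500 equiv | 110 °C | all else is in the flask from the start; the feed brings no volume worth counting |
| delta | 1.20 equiv | 0.500 equiv |  | everything together at the start at 80 °C, warmed to 110 °C at 2.5 h |
| beta | 1.20 equiv | 0.500 equiv (fed, over 2.5 h) |  | the addition at 80 °C, then warmed to 110 °C; the feed brings no volume worth counting |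
| alpha | 1.20 equiv | 0.500 equiv | 110 °C | everything together at the start |

    starting material + protic impurity → quenched substrate (k1 = 0.0091 M⁻¹ s⁻¹, Ea1 = 63.0 kJ mol⁻¹)
    second nucleophile + target → over-reaction product (k2 = 0.0094 M⁻¹ s⁻¹, Ea2 = 91.0 kJ mol⁻¹)
    second nucleophile + target ⇌ idle adduct, settled at all times (K3 = 11 M⁻¹, ΔH3 = 14.0 kJ mol⁻¹)
    starting material → intermediate (k4 = 0.0023 s⁻¹, Ea4 = 105 kJ mol⁻¹)
    second nucleophile + intermediate → other capture product (k5 = 0.025 M⁻¹ s⁻¹, Ea5 = 73.0 kJ mol⁻¹)
    first nucleophile + intermediate → target (k6 = 0.10 M⁻¹ s⁻¹, Ea6 = 72.0 kJ mol⁻¹)
    (constants at 110 °C)

- amounts and yields of target count idle adduct too
- the list of constants is for 110 °C, to be carried to other temperatures by the activation energies and enthalpies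

1. the flask that comes out highest in amount of over-reaction product, in percent of the starting material charged; "all alike" if 1.5 percentage points covers them all (zeta / epsilon / delta / beta / alpha / all alike)
2. amount of over-reaction product at the end, in percent of the starting material charged, zeta
3. amount of over-reaction product at the end, in percent of the starting material charged, epsilon
4. amount of over-reaction product at the end, in percent of the starting material charged, delta
5. amount of over-reaction product at the end, in percent of the starting material charged, beta
6. amount of over-reaction product at the end, in percent of the starting material charged, alpha

Solve flask alpha at both ends and join them. At the early end, hold both nucleophiles at their charges: the intermediate then divides between them with the selectivity factor 9.60, the rate of making target over the rate of capture. Next reckon the starting material lost to protic impurity, in two ways. With the impurity frozen at its charge, the quenched share is 16.5 %. That share would consume 33.0 % of the impurity, so take instead a mean impurity of 0.0417 M, which gives 14.2 %. The two ways part, and the frozen one cheats, since it keeps the charge of 0.0500 M where the mean reckoned for the step is lower; keep the second.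

Then 85.8 % of the starting material reaches the intermediate, and an amount equal to 8.10 % of the starting material charged is captured by second nucleophile. Divide by the charge to get the capture fraction, the part of the second nucleophile charge taken by the intermediate: 16.2 %. With the first nucleophile held at 1.20 equiv and the selectivity factor at 9.60, above one, the captured amount rises nearly in step with the charge of second nucleophile, so this fraction changes little with that charge.

At the late end, the reckoned target, 77.7 % of the starting material charged, exceeds what survives of the second nucleophile, so second nucleophile is the limiting reagent of the over-reaction, with a ceiling of 41.9 %, and 0.0358 M of target is reckoned to remain beside it. Treat the tail as pseudo-first-order and count the idle adduct: the half-life of the second nucleophile is 0.797 h, far shorter than the run of 12 h. My reckoning therefore puts alpha at its ceiling.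

The forecast names beta as highest and gives 14 % for zeta, 11 % for epsilon, 43 % for delta, 46 % for beta and 42 % for alpha, on the ground that “over-reaction drains whatever second nucleophile survives capture of the intermediate”.

The simulation gives beta as highest, with 16.5 % for zeta, 7.79 % for epsilon, 43.1 % for delta, 45.8 % for beta and 41.8 % for alpha, so the forecast is right on the flask and, within the tolerance, on each amount.

Alpha ends at 41.8 % against the ceiling of 41.9 %, with 8.16 % of other capture product and 0 % of second nucleophile left. In beta at 1.07 h, during the feed at 80 °C, the intermediate was going to target 22 times as fast as to capture, and the capture fraction of beta stands at 8.32 % at the end, lower than the 16.2 % reckoned for alpha. Now cut beta to 0.300 equiv of second nucleophile, all other charges held, and carry the fraction of beta over: the ceiling becomes 27.5 %. The computed flask gives 27.5 % of over-reaction product, with 2.49 % of other capture product.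

The constants used here were set for the occasion, and the outcome is calculated.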